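**Plan**
- **Cuts:** the C6–O cinnamate ester comes off first, then the C6–C7 bond of ring B. On ring A the C4–CH3, C5–C6 and C10–C9 bonds follow, leading back to 3-methylcyclohexenone, homoprenyl bromide, formaldehyde, a methyl nucleophile and 3-hydroxycinnamic acid.
- **Enabling feature:** C6 (oxygenated) and C7 are neighbours in ring B, and C7 carries an isopropyl group. C7=C11 can therefore be a prenyl-type alkene that accepts a C6 ketyl. The C4 hydroxyl of ring A lies syn-axial (β) to the C6 oxygen and can clamp samarium between O4 and O6.
- **Forward order:** ring A is bought. Conjugate addition with hydroxymethylation adds the chain and C6, methyl addition builds C4, and oxidation gives the hydroxy aldehyde. SmI2 closes ring B, and the aromatic acid is joined last.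
- **Stereochemistry:** C10 comes from a chiral NHC–copper catalyst and C5 from anti attack on the enolate. C4 comes from equatorial attack enforced by the axial C10 methyl, C6 from the samarium chelate, and C7 from the chair transition state. The E alkene comes from the commercial acid.

Key step: step 6

Assumption: the sense of induction of the NHC–copper catalyst follows the ligand enantiomer, so the antipode giving R at C10 is used, and minor stereoisomers from the first step are taken to be removable by chromatography at the silyl ether stage.

Step 1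
Reactants: 1 5-bromo-2-methylpent-2-ene; 2 3-methylcyclohex-2-en-1-one; 3 formaldehyde (monomer, gas from cracked paraformaldehyde)
Product: 6 (2S,3R)-2-(hydroxymethyl)-3-methyl-3-(4-methylpent-3-en-1-yl)cyclohexan-1-one, via homoprenylmagnesium bromide 4 (not isolated), via bromomagnesium enolate 5 (not isolated)
Conditions: Mg, Et2O, reflux (1 to 4); Cu(OTf)2 (3 mol %), 1-(1-hydroxy-3,3-dimethylbutan-2-yl)-3-mesityl-4,5-dihydro-1H-imidazol-3-ium hexafluorophosphate (single enantiomer, 4 mol %), Et2O, −30 °C, slow addition of 2; CH2O gas, −30 to 0 °C; aq. NH4Cl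
Reagents that add atoms: none
Why: Copper–NHC-catalysed asymmetric conjugate addition of a Grignard reagent to a β-methyl cyclohexenone is an established route to quaternary centres and fixes C10 (R) under ligand control, while the regiodefined enolate 5 is captured in an aldol reaction with monomeric formaldehyde by axial attack on the half-chair anti to the pseudoaxial homoprenyl chain, so that C6 ends trans to the chain (C5 S), the bias between methyl and chain being only modest.

Step 2
Reactants: 6 (2S,3R)-2-(hydroxymethyl)-3-methyl-3-(4-methylpent-3-en-1-yl)cyclohexan-1-one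
Product: 7 (2S,3R)-2-{[(tert-butyldimethylsilyl)oxy]methyl}-3-methyl-3-(4-methylpent-3-en-1-yl)cyclohexan-1-one
Conditions: TBSCl, imidazole, DMF, 0 °C to rt
Reagents that add atoms: tert-butyldimethylsilyl chloride, CC(C)(C)[Si](C)(C)Cl
Why: Imidazole-promoted silylation of the primary alcohol blocks retro-aldol loss of formaldehyde and dehydration in the next step, is too weakly basic to disturb C5, and gives a robust compound at which any C5 epimer can be removed and recycled by base equilibration.

Step 3
Reactants: 7 (2S,3R)-2-{[(tert-butyldimethylsilyl)oxy]methyl}-3-methyl-3-(4-methylpent-3-en-1-yl)cyclohexan-1-one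
Product: 8 (1S,2S,3R)-2-{[(tert-butyldimethylsilyl)oxy]methyl}-1,3-dimethyl-3-(4-methylpent-3-en-1-yl)cyclohexan-1-ol
Conditions: CeCl3 (anhydrous), MeMgBr, THF, −78 °C; then 7, −78 to −20 °C; aq. NH4Cl
Reagents that add atoms: methylmagnesium bromide, C[Mg]Br
Why: Organocerium 1,2-addition suppresses enolisation of the hindered, epimerisable ketone, and because the axial C10 methyl blocks the β face the methyl group enters along the equatorial trajectory from the α face, setting C4 with an axial β hydroxyl and an equatorial methyl.

Step 4
Reactants: 8 (1S,2S,3R)-2-{[(tert-butyldimethylsilyl)oxy]methyl}-1,3-dimethyl-3-(4-methylpent-3-en-1-yl)cyclohexan-1-ol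
Product: 9 (1S,2S,3R)-2-(hydroxymethyl)-1,3-dimethyl-3-(4-methylpent-3-en-1-yl)cyclohexan-1-ol
Conditions: n-Bu4NF, THF, 0 °C to rt
Reagents that add atoms: none
Why: Fluoride cleavage of a primary silyl ether is routine and leaves the tertiary alcohol, the trisubstituted alkene and all stereocentres untouched.

Step 5
Reactants: 9 (1S,2S,3R)-2-(hydroxymethyl)-1,3-dimethyl-3-(4-methylpent-3-en-1-yl)cyclohexan-1-ol
Product: 10 (1R,2S,6R)-2-hydroxy-2,6-dimethyl-6-(4-methylpent-3-en-1-yl)cyclohexane-1-carbaldehyde
Conditions: Dess–Martin periodinane, NaHCO3, CH2Cl2, 0 °C; used at once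
Reagents that add atoms: none
Why: Buffered Dess–Martin oxidation acts only on the primary alcohol (the tertiary one cannot be oxidised) and is neutral and fast enough to avoid C5 epimerisation, dehydration and retro-aldol cleavage of the β-hydroxy aldehyde.

Step 6
Reactants: 10 (1R,2S,6R)-2-hydroxy-2,6-dimethyl-6-(4-methylpent-3-en-1-yl)cyclohexane-1-carbaldehyde
Product: 11 eudesmane-4β,6β-diol, (1S,4aR,7S,8R,8aS)-1,4a-dimethyl-7-(propan-2-yl)decahydronaphthalene-1,8-diol
Conditions: SmI2 (4 equiv, 0.1 M in THF), t-BuOH (4 equiv), degassed THF, −20 °C to rt, slow addition of 10 (final 5 mM), no HMPA; aq. potassium sodium tartrate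
Reagents that add atoms: none
Why: Proposed new method: inner-sphere electron transfer from divalent samarium to the aldehyde, bound together with the neighbouring C4 hydroxyl, should give a C6 ketyl that attacks C7 of the trisubstituted alkene, and the tertiary C11 radical so formed is quenched by a second electron and a proton (or by hydrogen abstraction from THF) to leave the isopropyl group. The closest known reaction types are SmI2 ketyl–olefin cyclisations of unactivated olefinic carbonyl compounds (mostly 5-exo and usually run in the presence of HMPA) and the hydroxyl-directed SmI2 reduction of β-hydroxy ketones, whereas their combination in a six-membered closure onto an unactivated trisubstituted alkene has not been described. Ring B closes in the 6-exo-trig mode, attack at the less substituted alkene carbon being favoured by sterics and by formation of the tertiary radical, and because C6 and C9 are trans-diequatorial on the ring A chair only a trans-decalin can result. C6 is controlled by the six-membered trivalent samarium chelate spanning O4 and O6, which holds the ketyl oxygen axial on the β face, and this is why strongly coordinating additives are left out. C7 is controlled by the chair transition state in which the dimethylvinyl terminus lies pseudo-equatorial, so the isopropyl group ends equatorial (β) and H7 axial (α). The step needs cyclisation to outrun ketyl protonation, pinacol coupling and retro-aldol cleavage, which is served by the preorganised diequatorial geometry, by poorly acidic t-BuOH as the only proton source, by low temperature and by slow addition of 10 to excess reductant at high dilution.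

Step 7
Reactants: 12 (E)-3-hydroxycinnamic acid
Product: 13 tert-butyldimethylsilyl (E)-3-{3-[(tert-butyldimethylsilyl)oxy]phenyl}prop-2-enoate
Conditions: TBSCl (2.3 equiv), imidazole, DMF, rt
Reagents that add atoms: tert-butyldimethylsilyl chloride, CC(C)(C)[Si](C)(C)Cl
Why: Exhaustive silylation masks the phenol and at the same time provides a silyl ester that can be turned into the acid chloride without free HCl, the E alkene being that of the commercial acid.

Step 8
Reactants: 11 eudesmane-4β,6β-diol; 13 tert-butyldimethylsilyl (E)-3-{3-[(tert-butyldimethylsilyl)oxy]phenyl}prop-2-enoate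
Product: 15 4β-hydroxyeudesman-6β-yl (E)-3-{3-[(tert-butyldimethylsilyl)oxy]phenyl}prop-2-enoate, via silylated cinnamoyl chloride 14 (not isolated)
Conditions: 13, (COCl)2, DMF (cat.), CH2Cl2, 0 °C to rt, volatiles removed in vacuo; then 11, DMAP, Et3N, CH2Cl2, 0 to 40 °C
Reagents that add atoms: none
Why: Silyl esters give acid chlorides with oxalyl chloride and catalytic DMF under neutral conditions, and DMAP-catalysed acylation then occurs only at the secondary C6 hydroxyl because the tertiary C4 hydroxyl is too hindered to compete, with C6 retained since its C–O bond is not touched.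

Step 9
Reactants: 15 4β-hydroxyeudesman-6β-yl (E)-3-{3-[(tert-butyldimethylsilyl)oxy]phenyl}prop-2-enoate
Product: 16 4β-hydroxyeudesman-6β-yl (E)-3-(3-hydroxyphenyl)prop-2-enoate (CNP0283603.1)
Conditions: HF·pyridine, pyridine, THF, 0 °C
Reagents that add atoms: none
Why: Aryl silyl ethers are cleaved by buffered HF·pyridine well below the conditions that would harm the cinnamate, the tertiary alcohol or the E alkene, so the phenol should be released without acyl migration or elimination.

**Compound list**
1 | 5-bromo-2-methylpent-2-ene | CC(C)=CCCBr | starting material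
2 | 3-methylcyclohex-2-en-1-one | CC1=CC(=O)CCC1 | starting material
3 | formaldehyde | C=O | starting material
4 | (4-methylpent-3-en-1-yl)magnesium bromide | CC(C)=CCC[Mg]Br | intermediate
5 | bromomagnesium (3R)-3-methyl-3-(4-methylpent-3-en-1-yl)cyclohex-1-en-1-olate | CC(C)=CCC[C@@]1(C)CCCC(O[Mg]Br)=C1 | intermediate
6 | (2S,3R)-2-(hydroxymethyl)-3-methyl-3-(4-methylpent-3-en-1-yl)cyclohexan-1-one | CC(C)=CCC[C@@]1(C)CCCC(=O)[C@@H]1CO | intermediate
7 | (2S,3R)-2-{[(tert-butyldimethylsilyl)oxy]methyl}-3-methyl-3-(4-methylpent-3-en-1-yl)cyclohexan-1-one | CC(C)=CCC[C@@]1(C)CCCC(=O)[C@@H]1CO[Si](C)(C)C(C)(C)C | intermediate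
8 | (1S,2S,3R)-2-{[(tert-butyldimethylsilyl)oxy]methyl}-1,3-dimethyl-3-(4-methylpent-3-en-1-yl)cyclohexan-1-ol | CC(C)=CCC[C@@]1(C)CCC[C@](C)(O)[C@@H]1CO[Si](C)(C)C(C)(C)C | intermediate
9 | (1S,2S,3R)-2-(hydroxymethyl)-1,3-dimethyl-3-(4-methylpent-3-en-1-yl)cyclohexan-1-ol | CC(C)=CCC[C@@]1(C)CCC[C@](C)(O)[C@@H]1CO | intermediate
10 | (1R,2S,6R)-2-hydroxy-2,6-dimethyl-6-(4-methylpent-3-en-1-yl)cyclohexane-1-carbaldehyde | CC(C)=CCC[C@@]1(C)CCC[C@](C)(O)[C@@H]1C=O | intermediate
11 | eudesmane-4β,6β-diol, (1S,4aR,7S,8R,8aS)-1,4a-dimethyl-7-(propan-2-yl)decahydronaphthalene-1,8-diol | CC(C)[C@@H]1CC[C@@]2(C)CCC[C@](C)(O)[C@@H]2[C@@H]1O | intermediate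
12 | (E)-3-hydroxycinnamic acid | OC(=O)/C=C/c1cccc(O)c1 | starting material
13 | tert-butyldimethylsilyl (E)-3-{3-[(tert-butyldimethylsilyl)oxy]phenyl}prop-2-enoate | CC(C)(C)[Si](C)(C)OC(=O)/C=C/c1cccc(O[Si](C)(C)C(C)(C)C)c1 | intermediate
14 | (E)-3-{3-[(tert-butyldimethylsilyl)oxy]phenyl}prop-2-enoyl chloride | O=C(Cl)/C=C/c1cccc(O[Si](C)(C)C(C)(C)C)c1 | intermediate
15 | 4β-hydroxyeudesman-6β-yl (E)-3-{3-[(tert-butyldimethylsilyl)oxy]phenyl}prop-2-enoate | CC(C)[C@@H]1CC[C@@]2(C)CCC[C@](C)(O)[C@@H]2[C@@H]1OC(=O)/C=C/c1cccc(O[Si](C)(C)C(C)(C)C)c1 | intermediate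
16 | 4β-hydroxyeudesman-6β-yl (E)-3-(3-hydroxyphenyl)prop-2-enoate | CC(C)[C@@H]1CC[C@@]2(C)CCC[C@](C)(O)[C@@H]2[C@@H]1OC(=O)/C=C/c1cccc(O)c1 | target

Total step count: 9
Longest linear sequence: 8 steps (steps 1 to 6, 8 and 9)

**Steps most likely to fail**

**Step 6.** The slow 6-exo addition of a nucleophilic ketyl to an electron-rich alkene may be overtaken by simple reduction of the aldehyde, by pinacol dimerisation or by retro-aldol cleavage. Chelate control at C6 may also be lost.

**Step 1.** The two substituents at C10 are of similar size, so facial discrimination at C5 in the enolate capture may be poor. The ketol may also lose formaldehyde or water.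

The fallback sets out from enolate 5, which is quenched with Me3SiCl to give [(3R)-3-methyl-3-(4-methylpent-3-en-1-yl)cyclohex-1-en-1-yl]oxytrimethylsilane F1. This isolated silyl enol ether is then submitted to a catalyst-controlled aqueous Mukaiyama hydroxymethylation. The conditions are Sc(OTf)3 with enantiopure 6,6'-bis(1-hydroxy-2,2-dimethylpropyl)-2,2'-bipyridine, aq. CH2O, DME, −20 °C. The face of attack at C5 is then chosen by the reagent and not by the weak substrate bias. The sequence comes back to the route at ketol 6.

**Step 8.** The C6 hydroxyl is axial, is flanked by the isopropyl group, and is syn to the C10 methyl and C4 hydroxyl. Acylation by a conjugated acyl donor may therefore stall, or may be followed by acyl migration on forcing.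

The fallback sets out from diol 11 and builds the cinnamate in two stages.
- Carbodiimide esterification with diethylphosphonoacetic acid (DCC, DMAP, CH2Cl2), which acylates through a small ketene-like species, gives 4β-hydroxyeudesman-6β-yl 2-(diethoxyphosphoryl)acetate F2.
- A Horner–Wadsworth–Emmons reaction with commercial 3-[(tert-butyldimethylsilyl)oxy]benzaldehyde (LiCl, DBU, MeCN, rt) creates the E alkene.

The sequence rejoins the route at silyl ether 15.

Further compounds
F1 | step 1 | [(3R)-3-methyl-3-(4-methylpent-3-en-1-yl)cyclohex-1-en-1-yl]oxytrimethylsilane | CC(C)=CCC[C@@]1(C)CCCC(O[Si](C)(C)C)=C1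
F2 | step 8 | 4β-hydroxyeudesman-6β-yl 2-(diethoxyphosphoryl)acetate | CC(C)[C@@H]1CC[C@@]2(C)CCC[C@](C)(O)[C@@H]2[C@@H]1OC(=O)CP(=O)(OCC)OCC
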